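**The exposure.** The ratio of green's charged ligand times time to that of winter's last reading is 1.04, so we read green from winter.

in all of them: starting complex 0.40 M
- autumn: incoming ligand 0.21 M; run made earlier
- spring: incoming ligand 0.43 M; run made earlier
- winter: incoming ligand 1.2 M; run made earlier
- green: incoming ligand 1.00 M; time 25 h
- red: incoming ligand 0.200 M; time 25 h

| run | time / h | complex with one exchanged / % | complex with three exchanged / % |
|---|---|---|---|
| autumn | 4.00 | 3.4 | 0 |
| autumn | 8.00 | 5.4 | 0 |
| autumn | 10.0 | 6.4 | 0 |
| autumn | 15.0 | 8.9 | 0.1 |
| autumn | 20.0 | 10.9 | 0 |
| spring | 1.33 | 1.8 | 0.4 |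
| spring | 2.50 | 3.9 | 0.4 |
| spring | 5.00 | 7.6 | 0.2 |
| spring | 10.0 | 13.4 | 0.3 |
| spring | 20.0 | 20.9 | 0 |
| winter | 4.00 | 16.2 | 0.2 |
| winter | 8.00 | 27.9 | 0 |
| winter | 10.0 | 33.1 | 0.1 |
| winter | 15.0 | 40.2 | 0.1 |
| winter | 20.0 | 45.2 | 0 |

(each reading ± 0.3 percentage points)

- the numbers in the tables scatter with a standard deviation of 0.3 percentage points

1. which of these holds the largest part of the starting complex at the end of green (complex with two exchanged / starting complex / complex with three exchanged / complex with one exchanged)
2. which of these holds the largest part of the starting complex at the end of red (complex with two exchanged / starting complex / complex with three exchanged / complex with one exchanged)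
3. final complex with one exchanged in green, as a percentage of the starting complex charged

We work with the fraction of starting complex left. Holding the incoming ligand at its charge (pseudo-first-order), the logarithm of that fraction falls in proportion to c(incoming ligand) times time. We take winter's first reading as the whole loss of starting complex and scale it to green. This gives the exposure, minus the natural logarithm of the fraction left at the end: 0.921.

**The curve.** By our reckoning, complex with one exchanged starts in green at 0.0368 h⁻¹ of the charge. The fraction of starting complex left in green falls to 0.5 at 18.8 h. Winter shows the knee: its last interval climbs only 0.0100 h⁻¹. At 15.0 h, winter's 40.2% lies below the reckoned 51.5% left. At 20.0 h, its 45.2% lies above the reckoned 41.3%. So we expect green to cross before its end and to finish near 45.2%, with 39.8% left. For red we reckon 83.2% left.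

**The forecast.** It says starting complex for green, starting complex for red and 43%, calling green “one-exchanged about 43%, nearly a tie”. We differ: we expect a clear lead for complex with one exchanged.

**The flask.** Green gives complex with one exchanged at 44.3%, with 34.7% of starting complex left and 18.0% side product. Red gives starting complex at 80.8%.

    starting complex + incoming ligand → leaving ligand + complex with one exchanged (k = 6.92 × 10⁻⁴ M⁻¹ min⁻¹)
    complex with one exchanged + incoming ligand → leaving ligand + complex with two exchanged (k = 8.36 × 10⁻⁵ M⁻¹ min⁻¹)
    complex with two exchanged + incoming ligand → leaving ligand + complex with three exchanged (k = 2.36 × 10⁻⁵ M⁻¹ min⁻¹)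
    crystals ⇌ leaving ligand, rate k4*(cs4 - [leaving ligand]) while solid is left; crystals form when [leaving ligand] > cs4 (solubility = 0.370 M, k = 0.0787 min⁻¹)
    starting complex + complex with one exchanged → side product (k = 9.62 × 10⁻⁴ M⁻¹ min⁻¹)
    complex with three exchanged → over-reaction product (k = 1.19 × 10⁻⁶ min⁻¹)

Our green fraction left stood 5.1 points too high. A neighbouring flask, like green but charged with 0.60 M of incoming ligand, has exposure 0.552, so we reckon 57.6% left. That is 4.7 points above its 53% of starting complex, which exceeds its 30.8% of complex with one exchanged.

Readings and results are calculated with constants of no real substance, noise included.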